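If a flask may ask for gas faster than gas can enter solution, read that entry rate before anything else.

| flask | substrate | gas | temperature | remark | time |
|---|---|---|---|---|---|
| gamma | 0.14 M | 3.2 mM (held) | 20 °C | run made earlier |  |
| theta | 0.22 M | 3.2 mM (held) | 45 °C | run made earlier |  |
| Sunday's | 0.10 M | 3.2 mM (held) | 45 °C |  | 5.0 d |
| Tuesday's | 0.10 M | 3.2 mM (held) | 25 °C |  | 5.0 d |
| Saturday's | 0.10 M | 3.2 mM (held) | 65 °C |  | 5.0 d |

| run | time / d | target / % | isomer of the product / % | substrate / % |
|---|---|---|---|---|
| gamma | 2.00 | 51.8 | 2.2 | 48.3 |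
| gamma | 4.00 | 75.7 | 0 | 23.9 |
| gamma | 6.00 | 87.2 | 0 | 12.1 |
| gamma | 10.0 | 98.7 | 0 | 2.6 |
| gamma | 15.0 | 99.7 | 0.3 | 0 |
| theta | 0.417 | 21.3 | 4.4 | 75.8 |
| theta | 0.625 | 28.6 | 3.4 | 67.0 |
| theta | 0.833 | 39.7 | 8.4 | 53.5 |
| theta | 1.25 | 59.6 | 11.9 | 28.6 |
| theta | 2.00 | 86.4 | 14.1 | 0.4 |
| theta | 3.00 | 85.7 | 14.2 | 0 |
| theta | 5.00 | 85.8 | 15.0 | 0.7 |

(readings scatter by 1 percentage point)

- at the start none of the gas is in solution

- the flask that comes out highest in share of target in all that became target or isomer of the product, or "all alike" when all lie within 1.5 percentage points (Sunday's / Tuesday's / Saturday's / all alike)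
- share of target in all that became target or isomer of the product, Sunday's
- share of target in all that became target or isomer of the product, Tuesday's
- share of target in all that became target or isomer of the product, Saturday's

1. Read the ceiling. In the theta run, substrate falls nearly in a line from 75.8 % at 0.417 d to 28.6 % at 1.25 d. That is a loss of 0.125 M d⁻¹. Call this reading the gas ceiling, the loss of [substrate] that the held gas carries when its entry is the rate-limiting step.

2. Turn the temperature. The gamma run decays first order, with 0.346 d⁻¹. The gamma run's starting demand is 0.0484 M d⁻¹, below the ceiling. The theta run still reads on the ceiling at [substrate] of 0.0629 M, so read its rate constant as at least 1.98 d⁻¹. Reckon Sunday's starting demand at 0.198 M d⁻¹ or more, above the ceiling. For Tuesday's, allow a doubling of the gamma constant. Tuesday's demand is then reckoned at 0.0692 M d⁻¹, below the ceiling. Assume Saturday's sits on the ceiling too; no run tests the ceiling at that temperature.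

3. Turn the charge. At the ceiling, Sunday's drains in 0.802 d, sooner than the theta run's 1.76 d. The theta run's last reading gives a share of 85.1 %. Expect Sunday's, at the same temperature with less substrate, slightly above that reading.

4. Turn the time. Sunday's drain time is shorter than 5.0 d, and the theta run's target stays flat from 2.00 d to 5.00 d. Expect no gain in Sunday's from waiting.

5. The gamma run, below the ceiling, ends at a share of 99.7 %, higher than the theta run's 85.1 %, though those runs differ in both temperature and charge. Commit to Tuesday's as highest. Leave Saturday's share open: the ceiling gives its pace, not its split.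

6. The forecast names Tuesday's, with 88 % for Sunday's, 99 % for Tuesday's and 60 % for Saturday's, where it judges that “gas starvation is severe”.

7. The flask gives Tuesday's as highest, with 88.8 % for Sunday's, 99.9 % for Tuesday's and 91.1 % for Saturday's.

    substrate ⇌ tight pair (K = 0.00260, k = 9.06 × 10⁻⁶ s⁻¹, Ea = 111 kJ mol⁻¹, ΔH = −18.0 kJ mol⁻¹)
    tight pair ⇌ loose pair (K = 1.60, k = 7.72 × 10⁻⁴ s⁻¹, Ea = 98.0 kJ mol⁻¹, ΔH = −35.0 kJ mol⁻¹)
    partner + tight pair → target (k = 490 M⁻¹ s⁻¹, Ea = 39.0 kJ mol⁻¹)
    partner + loose pair → isomer of the product (k = 155 M⁻¹ s⁻¹, Ea = 41.0 kJ mol⁻¹)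
    gas ⇌ partner, rate k5*(csat - [partner]) (kL = 4.52 × 10⁻⁴ s⁻¹)
    (constants at 25 °C)

Saturday's holds 8.90 % of isomer of the product at 5.00 d, and Sunday's holds 11.2 %. For Sunday's, the ceiling puts half the charge at 0.401 d, and half of its turnover of substrate to tight pair is done by 0.401 d. For Saturday's, the ceiling puts 70 percent conversion at 0.562 d, and the flask reaches it at 0.561 d.

The readings are simulated with constants of no real substance; noise was put on by code.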